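**Retrosynthetic overview**
1. Target 3 is squalene (1) plus one H2O. In squalene numbering, only the C2–C7 ring bond and the C6–OH bond need to be made.
2. Both bonds form in one operation: H+ adds to C3, C7 closes onto C2, and water adds to the C6 cation 2, anti across the 6E alkene.
3. Ring A is the only ring formed. A cyclase variant that aborts at the monocyclic cation stops the cascade before ring B closes.
4. Squalene is C2-symmetric, so both termini give the same product. The remaining four alkenes, three of them E-configured, are bought rather than built.

Assumption: the recombinant Alicyclobacillus acidocaldarius squalene–hopene cyclase (AacSHC), expressed in E. coli from a synthetic gene, counts as a catalyst. Its preparation and screening are not counted as synthetic steps.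

**Step 1**
Reactants: 1 squalene
Product: 3 (1S,2S)-1,3,3-trimethyl-2-[(3E,7E,11E)-3,8,12,16-tetramethylheptadeca-3,7,11,15-tetraen-1-yl]cyclohexan-1-ol, via monocyclic tertiary cation 2 (not isolated)
Conditions: AacSHC D377C-derived water-capture variant (E. coli whole cells), 60 mM sodium citrate buffer pH 6.0, 0.2% sodium taurodeoxycholate, 50 °C, 48 h; hexane/EtOAc extraction, SiO2 (hydrocarbons elute first, 1 is recycled)
Reagents that add atoms: water, O
Why: Proposed new method: this is a proton-initiated cation–olefin monocyclisation ended by water capture inside a class-two terpene cyclase pocket, in which Asp376 protonates C3 of the chair-folded terminus, C7 closes on C2 from the face used for ring A of hopene (sets the ring CH as S), the D377C change (known to halt squalene at cation 2, which then normally loses a methyl proton to give 3-deoxyachilleol A) keeps ring B from closing, and a water held in an engineered polar cavity on the face that C11 would otherwise attack adds anti and equatorially, away from the axial methyl on C2 (sets the carbinol carbon as S, OH trans to the side chain); the closest known reaction types are that abortive monocyclisation and the stereospecific water quench of later cations by wild-type cyclases (hopan-22-ol, 8α-hydroxypolypoda-13,17,21-triene).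

Atom balance: C30H50 + H2O → C30H52O. The acid proton is returned by the captured water.

**Compound list**
1 | squalene, (6E,10E,14E,18E)-2,6,10,15,19,23-hexamethyltetracosa-2,6,10,14,18,22-hexaene | CC(C)=CCC/C(C)=C/CC/C(C)=C/CC/C=C(\C)CC/C=C(\C)CCC=C(C)C | starting material
2 | monocyclic tertiary cation: 1,3,3-trimethylcyclohexyl cation carrying the C21 tetraenyl chain at C2, ring CH fixed as in 3 | CC(C)=CCC/C(C)=C/CC/C(C)=C/CC/C=C(\C)CC[C@H]1C(C)(C)CCC[C+]1C | intermediate
3 | (1S,2S)-1,3,3-trimethyl-2-[(3E,7E,11E)-3,8,12,16-tetramethylheptadeca-3,7,11,15-tetraen-1-yl]cyclohexan-1-ol (equatorial OH trans to equatorial side chain, axial 1-methyl) | CC(C)=CCC/C(C)=C/CC/C(C)=C/CC/C=C(\C)CC[C@H]1C(C)(C)CCC[C@]1(C)O | target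

**Total step count:** 1. **Longest linear sequence:** 1.

**Steps most likely to fail** (the route has one step, so there is one entry)

Step 1 can fail in four ways:
- Cation 2 may lose a proton faster than it captures water, giving the exocyclic alkene.
- Some of the material may run on to bicyclic polypodatetraene-type products.
- Asp377 variants turn over slowly.
- Product 3 still carries a free isopropylidene terminus and could be taken up again by the enzyme.

Three measures limit these risks:
- Site-saturation libraries at Tyr420 and Leu607, which wall the ring A/ring B junction, are screened by GC-MS for the tertiary alcohol.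
- The reaction is stopped at partial conversion.
- Alcohol 3 separates easily from all hydrocarbon by-products on silica.

Fallback: this separates ring formation from C–O bond formation. It sets out from 1 and returns at 3.
- The plain D377C enzyme in the same buffer carries out the known elimination-terminated monocyclisation. It gives (S)-3-deoxyachilleol A F1, which has the same ring CH configuration as 3.
- Hg(OAc)2 (1.0 equiv) in THF/H2O 1:1 at 0 °C then performs a Markovnikov oxymercuration to the tertiary β-hydroxyalkylmercury acetate F2.
- This reaction strongly prefers the 1,1-disubstituted alkene over the four trisubstituted ones.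
- Water should enter equatorially because the axial approach is blocked by the axial methyl of the gem-dimethyl group. Labd-8(17)-enes behave the same way and give 8α-oxygenated labdanes.
- NaBH4 in aqueous NaOH at 0 °C, added to the same flask, replaces mercury by hydrogen and delivers 3.

**Further compounds**
F1 | step 1 | (S)-3-deoxyachilleol A, (1S)-2,2-dimethyl-6-methylidenecyclohexane bearing the (3E,7E,11E)-3,8,12,16-tetramethylheptadeca-3,7,11,15-tetraen-1-yl chain at C1 | CC(C)=CCC/C(C)=C/CC/C(C)=C/CC/C=C(\C)CC[C@H]1C(C)(C)CCCC1=C
F2 | step 1 | acetoxy{[(1S,2S)-1-hydroxy-3,3-dimethyl-2-[(3E,7E,11E)-3,8,12,16-tetramethylheptadeca-3,7,11,15-tetraen-1-yl]cyclohexyl]methyl}mercury | CC(C)=CCC/C(C)=C/CC/C(C)=C/CC/C=C(\C)CC[C@H]1C(C)(C)CCC[C@]1(C[Hg]OC(C)=O)O
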